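The six-membered ring is made from a cyclopentene by inserting one carbon: C4 lies between C3 and the oxygenated C5, which is cis-vicinal to C6–O, so ring atoms C1, C2, C3, C5 and C6 come from (S)-2-cyclopentene-1-acetic acid and C4 from dibromocarbene. In one operation silver(I) opens the gem-dibromocyclopropane fused at C3–C5 to the six-membered 2-bromoallyl cation, and the C6 ester delivers oxygen to C5 on its own face, giving the cis C5/C6 diol monoester with a C3=C4–Br handle for the methyl group. The precursor is a 6,6-dibromobicyclo[3.1.0]hexane carrying a C6 pivalate and the two-carbon C1 arm (as a primary pivalate) cis to each other and anti to the cyclopropane.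

Key step: step 6

Numbering used throughout: ring C1 (bears the side chain), C2 (CH2), C3/C4 (epoxide carbons, methyl on C4), C5 and C6 (angelate carbons); side chain C7 (exo-methylene carbon) and C8 (acetoxy carbon).

Assumption: acid 1 is bought as the (S)-enantiomer and borane 19 as its commercial pentane solution; the numbered starting materials are those whose carbon atoms end up in the target.

Design notes:
- The C1 arm passes through the key step as a primary pivalate (alcohol oxidation level). A cis γ-hydroxy ester on C1/C6 would close back to the lactone whenever the C6 oxygen is free, and an ester carbonyl on the arm would be a second internal nucleophile.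
- The participating ester is the pivalate, because an acetate is unlikely to survive the hydroxide needed to generate dibromocarbene.
- The prenyl group is built by allylboration and cross-metathesis, because prenyl-metal reagents bond through their γ-carbon and would give the reverse-prenyl isomer.

Step 1
Reactants: 1 (S)-2-cyclopentene-1-acetic acid
Product: 2 (3aS,6R,6aR)-6-iodohexahydro-2H-cyclopenta[b]furan-2-one (cis-fused, iodine trans to the ring oxygen)
Conditions: I2, KI, NaHCO3, THF/H2O, 0 °C → rt, dark
Reagents that add atoms: iodine, II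
Why: Iodolactonization, in which the carboxylate opens the iodonium ion anti at the ring carbon next to C1, so the γ-lactone is cis-fused (C6–O on the face of the C1 arm) and iodine sits trans on C5.

Step 2
Reactants: 2 the iodolactone
Product: 3 (3aS,6aR)-3,3a,4,6a-tetrahydro-2H-cyclopenta[b]furan-2-one (cis-fused allylic lactone)
Conditions: DBU, THF, reflux
Reagents that add atoms: none
Why: E2 dehydroiodination, in which only the C3 hydrogen is anti-periplanar to iodine (the C6 hydrogen is syn), so the alkene should form between C3 and C5 without touching C1 or C6.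

Step 3
Reactants: 3 the allylic lactone
Product: 4 (1R,5S)-5-(2-hydroxyethyl)cyclopent-2-en-1-ol (cis diol)
Conditions: LiAlH4, THF, 0 °C; H2O, aq NaOH work-up
Reagents that add atoms: none
Why: Lithium aluminium hydride reduction of the lactone to the 1,4-diol removes the carboxyl oxidation level, so the cis C6 hydroxyl can no longer relactonise, and no stereocentre is touched.

Step 4
Reactants: 4 the cis diol
Product: 5 (1R,5S)-5-[2-(pivaloyloxy)ethyl]cyclopent-2-en-1-yl pivalate
Conditions: PivCl, pyridine, DMAP (cat.), CH2Cl2, 0 °C → rt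
Reagents that add atoms: pivaloyl chloride, CC(C)(C)C(Cl)=O
Why: DMAP-catalysed acylation of both hydroxyls, giving the C6 pivalate that later acts as neighbouring group and a primary pivalate too remote to reach the ring.

Step 5
Reactants: 5 the bis-pivalate; 6 bromoform
Product: 7 (1R,2R,3S,5R)-6,6-dibromo-3-[2-(pivaloyloxy)ethyl]bicyclo[3.1.0]hexan-2-yl pivalate (ester and arm cis, both anti to the CBr2 bridge)
Conditions: CHBr3, 50% aq NaOH, BnEt3NCl (cat.), CH2Cl2, 0 °C → rt, vigorous stirring
Reagents that add atoms: bromoform, BrC(Br)Br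
Why: Phase-transfer (Makosza) dibromocyclopropanation, in which the electrophilic carbene should add to the only alkene from the face opposite the cis C1 arm and C6 pivalate, setting the ring-fusion centres C3 and C5 anti to both.

Step 6
Reactants: 7 the dibromocyclopropane
Product: 10 2-[(1S,5R,6R)-4-bromo-5-hydroxy-6-(pivaloyloxy)cyclohex-3-en-1-yl]ethyl pivalate (all-cis), via 2-bromoallyl cation 8 (not isolated), via dioxolanylium salt 9 (not isolated)
Conditions: AgBF4, CH2Cl2 (dry), 0 °C → rt, dark; then THF/sat. aq NaHCO3, 0 °C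
Reagents that add atoms: water, O
Why: Silver(I) removes the endo bromine (the one over the five-membered ring) in concert with disrotatory two-electron opening of the C3–C5 bond, the only orbital-symmetry-allowed mode that keeps the allyl cation inside the ring, so the carbene carbon becomes ring atom C4 of the cyclohexenyl 2-bromoallyl cation 8. The carbonyl oxygen of the cis C6 pivalate closes on C5 to the cis-fused five-membered dioxolanylium ion 9, and water then adds to its acyl carbon and the hemi-orthoester collapses to the cis hydroxy ester with C3=C4–Br left in place. The closest known reaction type is the silver-promoted electrocyclic ring expansion of ring-fused gem-dibromocyclopropanes with capture of the allyl cation by an internal nucleophile, joined to classical acyloxy neighbouring-group participation. The six-membered ring arises by ring expansion (cleavage of the shared cyclopropane bond) and not by cyclisation, while the transient dioxolane ring closes in a 5-exo sense on the allyl terminus. The single new stereocentre C5 is controlled by C6, since the tethered oxygen can reach C5 only on the face it already occupies. The step needs capture at C5 rather than C3 and syn to C6–O; the vicinal ester cannot reach C3, the non-nucleophilic counter-ion and dry medium withhold external nucleophiles until the quench, and the remote primary pivalate cannot compete.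

Step 7
Reactants: 10 the hydroxy pivalate
Product: 11 2-[(1S,5R,6R)-4-bromo-5,6-dihydroxycyclohex-3-en-1-yl]ethanol (all-cis triol)
Conditions: NaOMe, MeOH, 50 °C; Amberlite IR-120 (H+)
Reagents that add atoms: none
Why: Base-catalysed transesterification (Zemplén type) removes both pivalates, so any acyl migration between the cis C5 and C6 oxygens is without consequence, and the vinyl bromide and stereocentres are inert to methoxide.

Step 8
Reactants: 11 the triol
Product: 12 2-[(1S,5R,6R)-4-bromo-5,6-(isopropylidenedioxy)cyclohex-3-en-1-yl]ethanol (cis-fused acetonide, primary alcohol free)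
Conditions: Me2C(OMe)2, PPTS (cat.), acetone, rt; then MeOH, rt
Reagents that add atoms: 2,2-dimethoxypropane, COC(C)(C)OC
Why: Acid-catalysed acetonide formation selects the cis-vicinal C5/C6 diol (five-membered dioxolane) over the 1,4-related primary hydroxyl, whose mixed ketal, if formed, should fall off in the methanol quench.

Step 9
Reactants: 12 the bromo acetonide; 13 trimethylboroxine
Product: 14 2-[(1S,5S,6R)-5,6-(isopropylidenedioxy)-4-methylcyclohex-3-en-1-yl]ethanol
Conditions: (MeBO)3, Pd(dppf)Cl2·CH2Cl2 (cat.), K2CO3, 1,4-dioxane/H2O, 90 °C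
Reagents that add atoms: trimethylboroxine, CB1OB(C)OB(C)O1
Why: Suzuki–Miyaura methylation of the alkenyl bromide, a coupling that 2-bromoallylic acetonides undergo readily, with the free primary alcohol tolerated and no stereocentre involved.

Step 10
Reactants: 14 the primary alcohol
Product: 15 2-[(1S,5S,6R)-5,6-(isopropylidenedioxy)-4-methylcyclohex-3-en-1-yl]acetaldehyde
Conditions: Dess–Martin periodinane, NaHCO3, CH2Cl2, 0 °C → rt
Reagents that add atoms: none
Why: Dess–Martin oxidation under buffered conditions should leave the acetonide and the trisubstituted alkene alone, and C1 is β to the new carbonyl and cannot epimerise by enolisation.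

Step 11
Reactants: 15 the aldehyde; 16 Eschenmoser's salt (N,N-dimethylmethyleneiminium iodide)
Product: 18 2-[(1S,5S,6R)-5,6-(isopropylidenedioxy)-4-methylcyclohex-3-en-1-yl]prop-2-enal, via Mannich base 17 (not isolated)
Conditions: CH2=NMe2+ I−, Et3N, CH2Cl2, rt
Reagents that add atoms: Eschenmoser's salt, C=[N+](C)C.[I-]
Why: Mannich reaction of the aldehyde enol at C7 followed by elimination of dimethylamine (Eschenmoser methylenation) should give the 2-substituted acrolein, the transient C7 centre being lost.

Step 12
Reactants: 18 the enal; 19 (−)-B-allyldiisopinocampheylborane [(−)-Ipc2B(allyl), from (+)-α-pinene]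
Product: 21 (3S)-2-[(1S,5S,6R)-5,6-(isopropylidenedioxy)-4-methylcyclohex-3-en-1-yl]hexa-1,5-dien-3-ol, via borinate ester 20 (not isolated)
Conditions: 19 (1 M in pentane), Et2O, −78 °C; then 3 M NaOH, 30% H2O2, 0 °C → rt
Reagents that add atoms: (−)-B-allyldiisopinocampheylborane, C=CCB([C@@H]1C[C@@H]2C[C@H]([C@H]1C)C2(C)C)[C@@H]1C[C@@H]2C[C@H]([C@H]1C)C2(C)C
Why: Brown allylboration through a closed chair transition state, in which the (+)-α-pinene-derived reagent transfers allyl to the Si face of the aldehyde, which is (S) at C8 because C7 outranks the allyl carbon, and reagent control should dominate the remote C1 centre.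

Step 13
Reactants: 21 the homoallylic alcohol; 22 2-methyl-2-butene
Product: 23 (3S)-2-[(1S,5S,6R)-5,6-(isopropylidenedioxy)-4-methylcyclohex-3-en-1-yl]-6-methylhepta-1,5-dien-3-ol
Conditions: 2-methyl-2-butene (excess), Grubbs II (cat.), CH2Cl2, 40 °C
Reagents that add atoms: 2-methyl-2-butene, CC=C(C)C
Why: Olefin cross-metathesis, in which only the monosubstituted alkene is a reactive partner while the 1,1-disubstituted and trisubstituted alkenes are inert, so excess 2-methyl-2-butene should cap the chain as the prenyl group.

Step 14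
Reactants: 23 the prenyl alcohol; 24 acetic anhydride
Product: 25 (3S)-2-[(1S,5S,6R)-5,6-(isopropylidenedioxy)-4-methylcyclohex-3-en-1-yl]-6-methylhepta-1,5-dien-3-yl acetate
Conditions: Ac2O, pyridine, DMAP (cat.), CH2Cl2, 0 °C → rt
Reagents that add atoms: acetic anhydride, CC(=O)OC(C)=O
Why: DMAP-catalysed acetylation of the only free hydroxyl, with retention at C8.

Step 15
Reactants: 25 the acetonide acetate
Product: 26 (3S)-2-[(1S,5S,6R)-5,6-dihydroxy-4-methylcyclohex-3-en-1-yl]-6-methylhepta-1,5-dien-3-yl acetate
Conditions: AcOH/H2O (4:1), 40 °C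
Reagents that add atoms: none
Why: Mild aqueous-acid hydrolysis of the cis-fused acetonide, which the secondary allylic acetate, the exo-methylene and the prenyl alkene should tolerate.

Step 16
Reactants: 26 the diol acetate
Product: 27 the cis-epoxy diol (26 with C3=C4 epoxidised on the face of the C5 and C6 hydroxyls, methyl on C4 on the opposite face)
Conditions: VO(acac)2 (cat.), t-BuOOH (decane), CH2Cl2, 0 °C → rt
Reagents that add atoms: tert-butyl hydroperoxide, CC(C)(C)OO
Why: Vanadium-catalysed hydroxyl-directed epoxidation, in which the C5 allylic alkoxide binds the vanadium peroxide and delivers oxygen to C3=C4 from its own face, setting C3 and C4 cis to both hydroxyls, while the undirected prenyl and exo-methylene alkenes should react far more slowly.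

Step 17
Reactants: 27 the epoxy diol; 28 angelic acid
Product: 29 the target CNP0188566.2 (C5,C6-bis-angelate, C8 acetate)
Conditions: 28, 2,4,6-Cl3C6H2COCl, Et3N, toluene, rt, filter; then 27, toluene, 80 °C
Reagents that add atoms: angelic acid, C/C=C(/C)C(=O)O
Why: Yamaguchi-type esterification through the angelic 2,4,6-trichlorobenzoic mixed anhydride without nucleophilic catalyst, the established way to form angelates without Z→E isomerisation to tiglates, should acylate both secondary hydroxyls with retention.

Compound list
1 | (S)-2-cyclopentene-1-acetic acid | OC(=O)C[C@H]1C=CCC1 | starting material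
2 | (3aS,6R,6aR)-6-iodohexahydro-2H-cyclopenta[b]furan-2-one | O=C1C[C@@H]2CC[C@@H](I)[C@@H]2O1 | intermediate
3 | (3aS,6aR)-3,3a,4,6a-tetrahydro-2H-cyclopenta[b]furan-2-one | O=C1C[C@@H]2CC=C[C@@H]2O1 | intermediate
4 | (1R,5S)-5-(2-hydroxyethyl)cyclopent-2-en-1-ol | OCC[C@@H]1CC=C[C@@H]1O | intermediate
5 | (1R,5S)-5-[2-(pivaloyloxy)ethyl]cyclopent-2-en-1-yl pivalate | CC(C)(C)C(=O)OCC[C@@H]1CC=C[C@@H]1OC(=O)C(C)(C)C | intermediate
6 | bromoform | BrC(Br)Br | starting material
7 | (1R,2R,3S,5R)-6,6-dibromo-3-[2-(pivaloyloxy)ethyl]bicyclo[3.1.0]hexan-2-yl pivalate | CC(C)(C)C(=O)OCC[C@@H]1C[C@@H]2[C@H]([C@@H]1OC(=O)C(C)(C)C)C2(Br)Br | intermediate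
8 | ring-expanded 2-bromoallyl cation (charge shared by C3 and C5) | CC(C)(C)C(=O)OCC[C@@H]1C[CH+]C(Br)=C[C@@H]1OC(=O)C(C)(C)C | intermediate
9 | cis-fused 2-tert-butyl-1,3-dioxolan-2-ylium tetrafluoroborate on C5/C6 | CC(C)(C)C(=O)OCC[C@@H]1CC=C(Br)[C@@H]2OC(C(C)(C)C)=[O+][C@H]12.F[B-](F)(F)F | intermediate
10 | 2-[(1S,5R,6R)-4-bromo-5-hydroxy-6-(pivaloyloxy)cyclohex-3-en-1-yl]ethyl pivalate | CC(C)(C)C(=O)OCC[C@@H]1CC=C(Br)[C@H](O)[C@@H]1OC(=O)C(C)(C)C | intermediate
11 | 2-[(1S,5R,6R)-4-bromo-5,6-dihydroxycyclohex-3-en-1-yl]ethanol | OCC[C@@H]1CC=C(Br)[C@H](O)[C@@H]1O | intermediate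
12 | 2-[(1S,5R,6R)-4-bromo-5,6-(isopropylidenedioxy)cyclohex-3-en-1-yl]ethanol | OCC[C@@H]1CC=C(Br)[C@@H]2OC(C)(C)O[C@H]12 | intermediate
13 | trimethylboroxine | CB1OB(C)OB(C)O1 | starting material
14 | 2-[(1S,5S,6R)-5,6-(isopropylidenedioxy)-4-methylcyclohex-3-en-1-yl]ethanol | OCC[C@@H]1CC=C(C)[C@@H]2OC(C)(C)O[C@H]12 | intermediate
15 | 2-[(1S,5S,6R)-5,6-(isopropylidenedioxy)-4-methylcyclohex-3-en-1-yl]acetaldehyde | O=CC[C@@H]1CC=C(C)[C@@H]2OC(C)(C)O[C@H]12 | intermediate
16 | Eschenmoser's salt (N,N-dimethylmethyleneiminium iodide) | C=[N+](C)C.[I-] | starting material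
17 | Mannich base, 3-(dimethylamino)-2-(ring)propanal, both C7 epimers | CN(C)CC(C=O)[C@@H]1CC=C(C)[C@@H]2OC(C)(C)O[C@H]12 | intermediate
18 | 2-[(1S,5S,6R)-5,6-(isopropylidenedioxy)-4-methylcyclohex-3-en-1-yl]prop-2-enal | C=C(C=O)[C@@H]1CC=C(C)[C@@H]2OC(C)(C)O[C@H]12 | intermediate
19 | (−)-B-allyldiisopinocampheylborane | C=CCB([C@@H]1C[C@@H]2C[C@H]([C@H]1C)C2(C)C)[C@@H]1C[C@@H]2C[C@H]([C@H]1C)C2(C)C | starting material
20 | diisopinocampheylborinate ester of 21 | C=C([C@H](CC=C)OB([C@@H]3C[C@@H]4C[C@H]([C@H]3C)C4(C)C)[C@@H]3C[C@@H]4C[C@H]([C@H]3C)C4(C)C)[C@@H]1CC=C(C)[C@@H]2OC(C)(C)O[C@H]12 | intermediate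
21 | (3S)-2-[(1S,5S,6R)-5,6-(isopropylidenedioxy)-4-methylcyclohex-3-en-1-yl]hexa-1,5-dien-3-ol | C=C([C@H](CC=C)O)[C@@H]1CC=C(C)[C@@H]2OC(C)(C)O[C@H]12 | intermediate
22 | 2-methyl-2-butene | CC=C(C)C | starting material
23 | (3S)-2-[(1S,5S,6R)-5,6-(isopropylidenedioxy)-4-methylcyclohex-3-en-1-yl]-6-methylhepta-1,5-dien-3-ol | C=C([C@H](CC=C(C)C)O)[C@@H]1CC=C(C)[C@@H]2OC(C)(C)O[C@H]12 | intermediate
24 | acetic anhydride | CC(=O)OC(C)=O | starting material
25 | (3S)-2-[(1S,5S,6R)-5,6-(isopropylidenedioxy)-4-methylcyclohex-3-en-1-yl]-6-methylhepta-1,5-dien-3-yl acetate | C=C([C@H](CC=C(C)C)OC(C)=O)[C@@H]1CC=C(C)[C@@H]2OC(C)(C)O[C@H]12 | intermediate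
26 | (3S)-2-[(1S,5S,6R)-5,6-dihydroxy-4-methylcyclohex-3-en-1-yl]-6-methylhepta-1,5-dien-3-yl acetate | C=C([C@H](CC=C(C)C)OC(C)=O)[C@@H]1CC=C(C)[C@H](O)[C@@H]1O | intermediate
27 | cis-epoxy diol (C3/C4 epoxide cis to the C5 and C6 hydroxyls and to the C1 side chain) | C=C([C@H](CC=C(C)C)OC(C)=O)[C@@H]1C[C@@H]2O[C@]2(C)[C@H](O)[C@@H]1O | intermediate
28 | angelic acid, (Z)-2-methylbut-2-enoic acid | C/C=C(/C)C(=O)O | starting material
29 | CNP0188566.2 | C=C([C@H](CC=C(C)C)OC(C)=O)[C@@H]1C[C@@H]2O[C@]2(C)[C@H](OC(=O)/C(C)=C\C)[C@@H]1OC(=O)/C(C)=C\C | target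

Total step count: 17. Longest linear sequence: 17 steps (1 → 29).

Steps most likely to fail

Step 6 (ring expansion with internal capture). The ester next to the developing cation may slow ionisation, and the allyl cation may lose a proton or be taken at C3 by an external nucleophile before the neighbouring group closes. The fallback ends the capture irreversibly with a carbonate and sets out from diol 4. Boc2O and DMAP in MeCN should give the bis(tert-butyl carbonate) F1. Bromoform, 50% NaOH and BnEt3NCl should convert it into the anti dibromocyclopropane F2. AgBF4 with 2,6-di-tert-butylpyridine in CH2Cl2 should then let the C6 carbonate carbonyl close on C5 with loss of the tert-butyl cation as isobutene, giving the cis-fused cyclic carbonate F3. NaOMe in MeOH cleaves both carbonates and returns to the route at triol 11.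

Step 17 (bis-angeloylation). The second hydroxyl, flanked by the epoxide and the side chain, may acylate incompletely, and forcing conditions may cause Z→E isomerisation of the angeloyl group or opening of the epoxide. The fallback builds the Z-enoates on the molecule and sets out from epoxy diol 27. Esterification of both hydroxyls with 2-[bis(2,2,2-trifluoroethoxy)phosphoryl]propanoic acid (EDC·HCl, DMAP, CH2Cl2) should give the bis(phosphonopropionate) F4. Still–Gennari olefination with acetaldehyde (KHMDS, 18-crown-6, THF, −78 °C) should then form both (Z)-2-methylbut-2-enoates and arrive at target 29.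

Step 12 (allylboration at C8). Facial selectivity may be poor if the C1 centre opposes the reagent (mismatched double diastereoselection) or the 2-substituent of the enal erodes it. The fallback sets C8 by ketone reduction and starts from enal 18. Allylmagnesium bromide in THF at −78 °C, with no stereocontrol needed, should give 21 together with its C8 epimer F5. Dess–Martin oxidation of the mixture should give the single dienone F6. Corey–Bakshi–Shibata reduction with the (R)-methyl oxazaborolidine and catecholborane in toluene at −78 °C, the alkenyl branch acting as the large group, should return 21.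

Further compounds
F1 | step 6 | (1R,5S)-5-[2-(tert-butoxycarbonyloxy)ethyl]cyclopent-2-en-1-yl tert-butyl carbonate | CC(C)(C)OC(=O)OCC[C@@H]1CC=C[C@@H]1OC(=O)OC(C)(C)C
F2 | step 6 | 6,6-dibromobicyclo[3.1.0]hexane bis(tert-butyl carbonate), carbonate and arm cis and anti to the CBr2 bridge | CC(C)(C)OC(=O)OCC[C@@H]1C[C@@H]2[C@H]([C@@H]1OC(=O)OC(C)(C)C)C2(Br)Br
F3 | step 6 | cis-fused C5/C6 cyclic carbonate of the 4-bromocyclohex-3-ene, arm as tert-butyl carbonate | CC(C)(C)OC(=O)OCC[C@@H]1CC=C(Br)[C@@H]2OC(=O)O[C@H]12
F4 | step 17 | C5,C6-bis{2-[bis(2,2,2-trifluoroethoxy)phosphoryl]propanoate} of 27 | C=C([C@H](CC=C(C)C)OC(C)=O)[C@@H]1C[C@@H]2O[C@]2(C)[C@H](OC(=O)C(C)P(=O)(OCC(F)(F)F)OCC(F)(F)F)[C@@H]1OC(=O)C(C)P(=O)(OCC(F)(F)F)OCC(F)(F)F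
F5 | step 12 | (3R)-epimer of 21 at C8 | C=C([C@@H](CC=C)O)[C@@H]1CC=C(C)[C@@H]2OC(C)(C)O[C@H]12
F6 | step 12 | 2-[(1S,5S,6R)-5,6-(isopropylidenedioxy)-4-methylcyclohex-3-en-1-yl]hexa-1,5-dien-3-one | C=CCC(=O)C(=C)[C@@H]1CC=C(C)[C@@H]2OC(C)(C)O[C@H]12
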